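**Strategy.** Numbered as a 2-naphthol (ring A: C4a–C8a; ring B: C1–C4), the target hides an aldol retron: O–C2, C3 and the exocyclic CH2 are the enol of a β-aryl ketone, and C3=C4 is an aldol-condensation alkene. Everything rests on cutting the CH2–aryl bond to the guaiacyl ring together with C3–C4. In one operation a rhodium-catalysed conjugate addition of a guaiacylboronic acid to a vinyl ketone forges the CH2–aryl bond, the enolate closes ring B onto a diaryl ketone, and dehydration aromatises it. The precursor is an open-chain 2-aroylbenzyl β-acetoxyethyl ketone containing no naphthalene; the enone is unmasked in the flask.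

Key step: step 6

Remark on naming: ring C is the 4-hydroxy-2-methoxyphenyl ring on C4 and ring D is the guaiacyl ring; the target has no stereocentre.
Assumption: compounds 1, 3, 7 and 10 are taken as catalogue compounds (each is otherwise one benzylation or acetylation away from syringaldehyde, 4-bromo-3-methoxyphenol, but-3-yn-1-ol or the free phenol boronic ester).

**Route**

Step 1
Reactants: 1 4-(benzyloxy)-3,5-dimethoxybenzaldehyde
Product: 2 4-(benzyloxy)-2-bromo-3,5-dimethoxybenzaldehyde
Conditions: NBS (1.05 equiv), MeCN, 25 °C, dark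
Reagents that add atoms: N-bromosuccinimide O=C1CCC(=O)N1Br
Why: Electrophilic aromatic bromination, in which C2 and C6 of 1 are equivalent and each is ortho to one methoxy group and para to the other, so a single monobromide should form while the formyl group discourages a second bromination.

Step 2
Reactants: 2 4-(benzyloxy)-2-bromo-3,5-dimethoxybenzaldehyde; 3 4-(benzyloxy)-1-bromo-2-methoxybenzene
Product: 5 racemic [4-(benzyloxy)-2-bromo-3,5-dimethoxyphenyl][4-(benzyloxy)-2-methoxyphenyl]methanol, via arylmagnesium bromide 4 (not isolated)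
Conditions: 3, Mg turnings, cat. I2, THF, 65 °C; then 2, THF, −20 to 0 °C; aq. NH4Cl
Reagents that add atoms: none
Why: Grignard addition to an aldehyde, in which reagent 4 should add to the formyl group much faster than it exchanges with the aryl bromide of 2, and the new carbinol stereocentre is formed as a racemate that step 3 removes.

Step 3
Reactants: 5 racemic [4-(benzyloxy)-2-bromo-3,5-dimethoxyphenyl][4-(benzyloxy)-2-methoxyphenyl]methanol
Product: 6 [4-(benzyloxy)-2-bromo-3,5-dimethoxyphenyl][4-(benzyloxy)-2-methoxyphenyl]methanone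
Conditions: Dess–Martin periodinane (1.2 equiv), CH2Cl2, 25 °C
Reagents that add atoms: none
Why: Dess–Martin oxidation of a secondary diarylcarbinol to the diaryl ketone under neutral conditions that should leave the aryl bromide and the benzyl ethers untouched.

Step 4
Reactants: 6 [4-(benzyloxy)-2-bromo-3,5-dimethoxyphenyl][4-(benzyloxy)-2-methoxyphenyl]methanone; 7 but-3-yn-1-yl acetate
Product: 8 4-{3-(benzyloxy)-6-[4-(benzyloxy)-2-methoxybenzoyl]-2,4-dimethoxyphenyl}but-3-yn-1-yl acetate
Conditions: PdCl2(MeCN)2 (3 mol %), XPhos (9 mol %), Cs2CO3 (2 equiv), MeCN, 70 °C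
Reagents that add atoms: none
Why: Copper-free Sonogashira coupling, in which the ortho aroyl group activates the hindered C–Br bond toward oxidative addition to zerovalent palladium, the bulky biarylphosphine carries di-ortho-substituted bromides, and carbonate in dry MeCN should leave the acetate intact.

Step 5
Reactants: 8 4-{3-(benzyloxy)-6-[4-(benzyloxy)-2-methoxybenzoyl]-2,4-dimethoxyphenyl}but-3-yn-1-yl acetate
Product: 9 4-{3-(benzyloxy)-6-[4-(benzyloxy)-2-methoxybenzoyl]-2,4-dimethoxyphenyl}-3-oxobutyl acetate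
Conditions: NaAuCl4·2H2O (5 mol %), 1,4-dioxane/H2O 10:1, 50 °C
Reagents that add atoms: water O
Why: Gold-catalysed alkyne hydration with neighbouring-carbonyl participation, in which 6-endo-dig attack of the benzophenone oxygen on the alkyne bound to trivalent gold should place the new carbonyl on the alkyne carbon remote from ring A and so give the 1,5-diketone, not the aryl ketone.

Step 6
Reactants: 9 4-{3-(benzyloxy)-6-[4-(benzyloxy)-2-methoxybenzoyl]-2,4-dimethoxyphenyl}-3-oxobutyl acetate; 10 [4-(benzyloxy)-3-methoxyphenyl]boronic acid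
Product: 13 7-(benzyloxy)-3-[4-(benzyloxy)-3-methoxybenzyl]-4-[4-(benzyloxy)-2-methoxyphenyl]-6,8-dimethoxynaphthalen-2-ol, via vinyl ketone 11 (not isolated), via aldol adduct 12 (not isolated)
Conditions: [Rh(cod)Cl]2 (2.5 mol %), 10 (2 equiv), KOH (5 equiv), 1,4-dioxane/H2O 10:1, argon, slow addition of 9 at 25 °C, then 90 °C; aq. HCl work-up
Reagents that add atoms: none
Why: Rhodium-catalysed conjugate addition–aldol cyclisation (Hayashi–Miyaura addition followed by intramolecular aldol condensation): hydroxide unmasks vinyl ketone 11 by E1cB loss of acetate, the aryl group passes from boron to monovalent rhodium and inserts the enone in a 1,4 sense so that the aryl carbon bonds to the terminal CH2, and the C3 enolate (rhodium-bound or, after protonation, re-formed by KOH) adds to the diaryl ketone to give aldol adduct 12. Ring B is closed by this 6-(enolendo)-exo-trig aldol addition, and E1cB dehydration across C3–C4 followed by tautomerisation of the naphthalen-2(1H)-one makes it aromatic, which should render the sequence irreversible. The closest known reaction types are the rhodium-catalysed tandem conjugate arylation–aldol cyclisation of keto-enones with arylboronic acids and the base-induced recyclisation of 2-acylbenzyl ketones to 2-naphthols. The two stereocentres of 12 (C3 and C4) are transient and vanish on aromatisation, so no stereocontrol is needed. The step needs 1,4- over 1,2-addition, secured by the preference of arylrhodium for the unhindered vinyl ketone over the hindered diaryl ketone; it needs a single aldol mode, secured because the diaryl ketone cannot enolise and only the C3 enolate reaches it through a six-membered transition state (the C1 enolate would close a four-membered ring); and the substitution pattern of ring D is fixed by the ipso carbon of the boronic acid. Slow addition of 9 keeps the concentration of the polymerisable enone low.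

Step 7
Reactants: 13 7-(benzyloxy)-3-[4-(benzyloxy)-3-methoxybenzyl]-4-[4-(benzyloxy)-2-methoxyphenyl]-6,8-dimethoxynaphthalen-2-ol
Product: 14 3-(4-hydroxy-3-methoxybenzyl)-4-(4-hydroxy-2-methoxyphenyl)-6,8-dimethoxynaphthalene-2,7-diol
Conditions: H2 (1 atm), 10% Pd/C, EtOAc/MeOH 1:1, 25 °C, degassed solvents
Reagents that add atoms: none
Why: Catalytic hydrogenolysis of the three benzyl aryl ethers over palladium on carbon, under which the naphthalene, the diarylmethane CH2 and the methyl ethers should stay intact.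

**Compound list**

1 | 4-(benzyloxy)-3,5-dimethoxybenzaldehyde | O=Cc1cc(OC)c(OCc2ccccc2)c(OC)c1 | starting material
2 | 4-(benzyloxy)-2-bromo-3,5-dimethoxybenzaldehyde | O=Cc1cc(OC)c(OCc2ccccc2)c(OC)c1Br | intermediate
3 | 4-(benzyloxy)-1-bromo-2-methoxybenzene | COc1cc(OCc2ccccc2)ccc1Br | starting material
4 | [4-(benzyloxy)-2-methoxyphenyl]magnesium bromide (formed in the flask) | COc1cc(OCc2ccccc2)ccc1[Mg]Br | intermediate
5 | racemic [4-(benzyloxy)-2-bromo-3,5-dimethoxyphenyl][4-(benzyloxy)-2-methoxyphenyl]methanol | OC(c1cc(OC)c(OCc2ccccc2)c(OC)c1Br)c1ccc(OCc2ccccc2)cc1OC | intermediate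
6 | [4-(benzyloxy)-2-bromo-3,5-dimethoxyphenyl][4-(benzyloxy)-2-methoxyphenyl]methanone | O=C(c1cc(OC)c(OCc2ccccc2)c(OC)c1Br)c1ccc(OCc2ccccc2)cc1OC | intermediate
7 | but-3-yn-1-yl acetate | CC(=O)OCCC#C | starting material
8 | 4-{3-(benzyloxy)-6-[4-(benzyloxy)-2-methoxybenzoyl]-2,4-dimethoxyphenyl}but-3-yn-1-yl acetate | CC(=O)OCCC#Cc1c(OC)c(OCc2ccccc2)c(OC)cc1C(=O)c1ccc(OCc2ccccc2)cc1OC | intermediate
9 | 4-{3-(benzyloxy)-6-[4-(benzyloxy)-2-methoxybenzoyl]-2,4-dimethoxyphenyl}-3-oxobutyl acetate | CC(=O)OCCC(=O)Cc1c(OC)c(OCc2ccccc2)c(OC)cc1C(=O)c1ccc(OCc2ccccc2)cc1OC | intermediate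
10 | [4-(benzyloxy)-3-methoxyphenyl]boronic acid | COc1cc(B(O)O)ccc1OCc1ccccc1 | starting material
11 | 1-{3-(benzyloxy)-6-[4-(benzyloxy)-2-methoxybenzoyl]-2,4-dimethoxyphenyl}but-3-en-2-one (formed in the flask) | C=CC(=O)Cc1c(OC)c(OCc2ccccc2)c(OC)cc1C(=O)c1ccc(OCc2ccccc2)cc1OC | intermediate
12 | 7-(benzyloxy)-3-[4-(benzyloxy)-3-methoxybenzyl]-4-[4-(benzyloxy)-2-methoxyphenyl]-4-hydroxy-6,8-dimethoxy-3,4-dihydronaphthalen-2(1H)-one (formed in the flask; mixture of racemic diastereomers) | O=C1Cc2c(OC)c(OCc3ccccc3)c(OC)cc2C(O)(c2ccc(OCc3ccccc3)cc2OC)C1Cc1ccc(OCc2ccccc2)c(OC)c1 | intermediate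
13 | 7-(benzyloxy)-3-[4-(benzyloxy)-3-methoxybenzyl]-4-[4-(benzyloxy)-2-methoxyphenyl]-6,8-dimethoxynaphthalen-2-ol | COc1cc(Cc2c(O)cc3c(OC)c(OCc4ccccc4)c(OC)cc3c2-c2ccc(OCc3ccccc3)cc2OC)ccc1OCc1ccccc1 | intermediate
14 | 3-(4-hydroxy-3-methoxybenzyl)-4-(4-hydroxy-2-methoxyphenyl)-6,8-dimethoxynaphthalene-2,7-diol | COc1cc(Cc2c(O)cc3c(OC)c(O)c(OC)cc3c2-c2ccc(O)cc2OC)ccc1O | target

**Step count**

Total steps: 7. Longest linear sequence: 7 steps (1 → 2 → 5 → 6 → 8 → 9 → 13 → 14).

**Steps most likely to fail**

Step 6. The unmasked enone may oligomerise under base before it is arylated, the electron-rich boronic acid may protodeboronate, or the aldol closure may stall at the hindered diaryl ketone. The fallback sets out from 9 and comes back at 13; it takes the cascade apart and delivers the aryl group by stoichiometric organocopper chemistry. Et3N in CH2Cl2 at 0 °C eliminates acetic acid from 9 to give vinyl ketone 11, which is used at once. Commercial 1-(benzyloxy)-4-bromo-2-methoxybenzene and Mg in THF give [4-(benzyloxy)-3-methoxyphenyl]magnesium bromide F1. With CuBr·SMe2 (10 mol %) in THF at −40 °C this should add 1,4 to 11 and, after aq. NH4Cl, give the open 1,5-diketone 1-{3-(benzyloxy)-6-[4-(benzyloxy)-2-methoxybenzoyl]-2,4-dimethoxyphenyl}-4-[4-(benzyloxy)-3-methoxyphenyl]butan-2-one F2. KOH in EtOH at 60 °C then closes ring B by aldol condensation and aromatisation to 13.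

Step 5. The benzophenone oxygen may attack in the 5-exo mode, or water may add directly at the aryl-bound alkyne carbon; either would place the carbonyl next to ring A. The acetate may also be lost in part. The fallback sets out from 8 and comes back at 9; it replaces catalytic hydration by a stoichiometric protic cyclisation to an isolable heteroaromatic salt. HBF4·OEt2 in CH2Cl2 at 0 °C should convert 8 into 3-(2-acetoxyethyl)-6-(benzyloxy)-1-[4-(benzyloxy)-2-methoxyphenyl]-5,7-dimethoxy-2-benzopyrylium tetrafluoroborate F3, precipitated with Et2O. Its six-membered ring fixes the oxygen on the remote alkyne carbon. Stirring F3 with aqueous NaOAc in MeCN at 25 °C opens the pseudobase to 9.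

Step 4. Oxidative addition may be slow at the electron-rich C–Br bond flanked by a methoxy and an aroyl group, so that hydrodebromination and alkyne oligomerisation take over. The fallback sets out from 2 and comes back at 8; it moves the coupling to the less encumbered aldehyde stage and changes the order of events. Aldehyde 2 and commercial but-3-yn-1-ol (PdCl2(MeCN)2, XPhos, Cs2CO3, MeCN, 60 °C) should give 4-(benzyloxy)-2-(4-hydroxybut-1-yn-1-yl)-3,5-dimethoxybenzaldehyde F4. Grignard reagent 4 (2.5 equiv, THF, −20 °C) adds to the formyl group to give racemic 4-{3-(benzyloxy)-6-[[4-(benzyloxy)-2-methoxyphenyl](hydroxy)methyl]-2,4-dimethoxyphenyl}but-3-yn-1-ol F5. MnO2 in CH2Cl2 oxidises only the doubly benzylic carbinol to [4-(benzyloxy)-2-(4-hydroxybut-1-yn-1-yl)-3,5-dimethoxyphenyl][4-(benzyloxy)-2-methoxyphenyl]methanone F6. Ac2O, pyridine and cat. DMAP then give 8.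

**Further compounds**

F1 | step 6 | [4-(benzyloxy)-3-methoxyphenyl]magnesium bromide | COc1cc([Mg]Br)ccc1OCc1ccccc1
F2 | step 6 | 1-{3-(benzyloxy)-6-[4-(benzyloxy)-2-methoxybenzoyl]-2,4-dimethoxyphenyl}-4-[4-(benzyloxy)-3-methoxyphenyl]butan-2-one | O=C(Cc1c(OC)c(OCc2ccccc2)c(OC)cc1C(=O)c1ccc(OCc2ccccc2)cc1OC)CCc1ccc(OCc2ccccc2)c(OC)c1
F3 | step 5 | 3-(2-acetoxyethyl)-6-(benzyloxy)-1-[4-(benzyloxy)-2-methoxyphenyl]-5,7-dimethoxy-2-benzopyrylium tetrafluoroborate | CC(=O)OCCc1cc2c(OC)c(OCc3ccccc3)c(OC)cc2c(-c2ccc(OCc3ccccc3)cc2OC)[o+]1.F[B-](F)(F)F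
F4 | step 4 | 4-(benzyloxy)-2-(4-hydroxybut-1-yn-1-yl)-3,5-dimethoxybenzaldehyde | O=Cc1cc(OC)c(OCc2ccccc2)c(OC)c1C#CCCO
F5 | step 4 | racemic 4-{3-(benzyloxy)-6-[[4-(benzyloxy)-2-methoxyphenyl](hydroxy)methyl]-2,4-dimethoxyphenyl}but-3-yn-1-ol | OCCC#Cc1c(OC)c(OCc2ccccc2)c(OC)cc1C(O)c1ccc(OCc2ccccc2)cc1OC
F6 | step 4 | [4-(benzyloxy)-2-(4-hydroxybut-1-yn-1-yl)-3,5-dimethoxyphenyl][4-(benzyloxy)-2-methoxyphenyl]methanone | OCCC#Cc1c(OC)c(OCc2ccccc2)c(OC)cc1C(=O)c1ccc(OCc2ccccc2)cc1OC
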